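**Assumption:** the target SMILES has no stereocentres (the molecule is achiral), so there is no enantiomer to control and no stereochemical step is needed.

## Retrosynthetic overview

1. Target 10 comes from its benzyl ester 9 by hydrogenolysis.
2. The usual depside disconnection (A‑ring acid + B‑ring phenol) is avoided: the chlorinated A ring is built de novo on the finished ester linkage by a Diels–Alder/aromatization of aryl hex‑2‑ynoate 5 with chloro‑Brassard diene 8.
3. The ynoate supplies C1, C6, the propyl group and the depside C=O; the diene supplies C2–C5 with OH, Cl and OMe already in place, so no arene chlorination or selective O‑methylation is needed.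
4. 5 comes from benzyl divarinate 3 and hex‑2‑ynoic acid 4; 3 comes from divarinol 1 by ortho‑carboxylation and benzylation. 8 comes from methyl 2‑chloroacetoacetate 6 in two steps.
5. Ring order: the B ring is bought as an arene; the A ring is formed in the penultimate step.

## Route

**Step 1**
Reactants: 1, 5‑propylbenzene‑1,3‑diol (divarinol)
Product: 2, 2,4‑dihydroxy‑6‑propylbenzoic acid (divarinic acid)
Conditions: MeOMgOCO2Me (2 M in DMF), 120 °C, 3 h; then cold aq. HCl
Reagents that add atoms: methyl magnesium carbonate, COC(=O)O[Mg]OC (delivers CO2, O=C=O)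
Why: Kolbe–Schmitt‑type ortho‑carboxylation with Stiles' reagent, where the Mg chelate directs CO2 ortho to OH and next to the alkyl group, as in the olivetol → olivetolic acid conversion.

**Step 2**
Reactants: 2, 2,4‑dihydroxy‑6‑propylbenzoic acid
Product: 3, benzyl 2,4‑dihydroxy‑6‑propylbenzoate
Conditions: BnBr (1.05 equiv), KHCO3, DMF, rt
Reagents that add atoms: benzyl bromide, BrCc1ccccc1
Why: Carboxylate SN2 O‑alkylation; bicarbonate deprotonates only the acid, so the phenols are not benzylated.

**Step 3**
Reactants: 3, benzyl 2,4‑dihydroxy‑6‑propylbenzoate; 4, hex‑2‑ynoic acid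
Product: 5, benzyl 4‑(hex‑2‑ynoyloxy)‑2‑hydroxy‑6‑propylbenzoate
Conditions: DCC (1.05 equiv), DMAP (5 mol %), CH2Cl2, 0 °C
Reagents that add atoms: none (4 is listed as a reactant)
Why: Steglich esterification, selective for the free 4‑OH because the 2‑OH is hydrogen‑bonded to the ester carbonyl and hindered; low temperature and little DMAP suppress ynoate → allenoate isomerization.

**Step 4**
Reactants: 6, methyl 2‑chloro‑3‑oxobutanoate (methyl 2‑chloroacetoacetate)
Product: 7, methyl 2‑chloro‑3‑methoxybut‑2‑enoate (E/Z mixture, inconsequential)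
Conditions: HC(OMe)3, cat. H2SO4, MeOH, rt; then distil from cat. TsOH (–MeOH)
Reagents that add atoms: trimethyl orthoformate, COC(OC)OC
Why: Acid‑catalysed ketalization followed by elimination of MeOH gives the conjugated β‑methoxy enoate, the standard enol‑ether synthesis from β‑keto esters.

**Step 5**
Reactants: 7, methyl 2‑chloro‑3‑methoxybut‑2‑enoate
Product: 8, 2‑chloro‑1,3‑dimethoxy‑1‑(trimethylsilyloxy)buta‑1,3‑diene (used crude)
Conditions: LDA (1.1 equiv), THF, –78 °C; TMSCl, –78 → 0 °C; non‑aqueous work‑up (hexane, filter)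
Reagents that add atoms: chlorotrimethylsilane, C[Si](C)(C)Cl
Why: Brassard diene synthesis, i.e. γ‑deprotonation of the β‑methoxy enoate and O‑silylation of the dienolate; there is no α‑H, so only the γ‑CH3 can be deprotonated.

**Step 6 (key step)**
Reactants: 5, benzyl 4‑(hex‑2‑ynoyloxy)‑2‑hydroxy‑6‑propylbenzoate; 8, chloro‑Brassard diene (3 equiv)
Product: 9, benzyl 4‑[(3‑chloro‑2‑hydroxy‑4‑methoxy‑6‑propylbenzoyl)oxy]‑2‑hydroxy‑6‑propylbenzoate
Conditions: BSA (1.5 equiv), PhMe, rt, 1 h (transient TMS ether of the 2‑OH); then 8, 125 °C, sealed tube, 24 h; then 1 M HCl/THF, rt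
Reagents that add atoms: none (MeOSiMe3 is lost; TMS groups are removed on work‑up)
Why: Brassard/Danishefsky‑type vinylketene‑acetal Diels–Alder with an alkynoate, in which the nucleophilic CH2 terminus of 8 bonds to the propyl‑bearing β‑carbon and the ketene‑acetal carbon to the α‑carbon; the mixed methyl silyl ketal then collapses and the dienone tautomerizes to the chelated salicylate, placing 2‑OH, 3‑Cl, 4‑OMe and 6‑Pr by construction.

**Step 7**
Reactants: 9, benzyl ester of the depside
Product: 10, 3‑chlorodivaricatic acid, 4‑[(3‑chloro‑2‑hydroxy‑4‑methoxy‑6‑propylbenzoyl)oxy]‑2‑hydroxy‑6‑propylbenzoic acid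
Conditions: H2 (1 atm), 10 % Pd/C, EtOAc, rt, stop at 1 equiv H2 uptake
Reagents that add atoms: none
Why: Neutral benzyl‑ester hydrogenolysis, which is much faster than hydrodechlorination of an electron‑rich aryl chloride and leaves the aryl ester and phenols untouched.

## Compound list

1 | 5‑propylbenzene‑1,3‑diol (divarinol) | CCCc1cc(O)cc(O)c1 | starting material
2 | 2,4‑dihydroxy‑6‑propylbenzoic acid | CCCc1cc(O)cc(O)c1C(=O)O | intermediate
3 | benzyl 2,4‑dihydroxy‑6‑propylbenzoate | CCCc1cc(O)cc(O)c1C(=O)OCc1ccccc1 | intermediate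
4 | hex‑2‑ynoic acid | CCCC#CC(=O)O | starting material
5 | benzyl 4‑(hex‑2‑ynoyloxy)‑2‑hydroxy‑6‑propylbenzoate | CCCC#CC(=O)Oc1cc(O)c(C(=O)OCc2ccccc2)c(CCC)c1 | intermediate
6 | methyl 2‑chloro‑3‑oxobutanoate | CC(=O)C(Cl)C(=O)OC | starting material
7 | methyl 2‑chloro‑3‑methoxybut‑2‑enoate | COC(C)=C(Cl)C(=O)OC | intermediate
8 | 2‑chloro‑1,3‑dimethoxy‑1‑(trimethylsilyloxy)buta‑1,3‑diene | C=C(OC)C(Cl)=C(OC)O[Si](C)(C)C | intermediate
9 | benzyl 4‑[(3‑chloro‑2‑hydroxy‑4‑methoxy‑6‑propylbenzoyl)oxy]‑2‑hydroxy‑6‑propylbenzoate | CCCc1cc(OC(=O)c2c(CCC)cc(OC)c(Cl)c2O)cc(O)c1C(=O)OCc1ccccc1 | intermediate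
10 | 3‑chlorodivaricatic acid | CCCc1cc(OC(=O)c2c(CCC)cc(OC)c(Cl)c2O)cc(O)c1C(=O)O | target

## Summary

Total steps: 7 (convergent: steps 1–3 and steps 4–5 meet at step 6).
Longest linear sequence: 5 steps (1 → 2 → 3 → 6 → 7).

Three steps most likely to fail, with fallbacks:

1. **Step 6 (Diels–Alder/aromatization).** The β‑alkyl ynoate and the 2‑chloro diene may react sluggishly, or the ketal may collapse the wrong way. Fallback: switch to a Lewis‑acid formal [3+3] (Chan type). Acylate 3 with chloroacetylketene (from 6‑(chloromethyl)‑2,2‑dimethyl‑1,3‑dioxin‑4‑one, PhMe, 110 °C) to give the aryl 4‑chloroacetoacetate, convert it to its 1,3‑bis(trimethylsilyloxy)diene, and condense with 1,1‑dimethoxyhex‑1‑en‑3‑one using TiCl4. This builds the same ring through different bonds, with Cl and OMe again pre‑placed.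

2. **Step 5 (lithium α‑chlorodienolate and labile diene).** The dienolate may decompose or C‑silylate. Fallback: avoid the lithium species by making the Chan‑type 2‑chloro‑1‑methoxy‑1,3‑bis(trimethylsilyloxy)buta‑1,3‑diene directly from 6 by soft enolization (TMSOTf/Et3N). The same cycloaddition then gives the 3‑chloro‑2,4‑dihydroxy A ring, and the non‑chelated 4‑OH is methylated afterwards (MeI, K2CO3, acetone).

3. **Step 7 (hydrogenolysis next to Ar–Cl).** Partial hydrodechlorination is possible. Fallback: change the protecting‑group strategy. Carry the B‑ring acid as its allyl ester from step 2 (allyl bromide/KHCO3) and remove it at the end with Pd(PPh3)4/PhSiH3, which needs no H2 and no nucleophilic amine that could cleave the depside ester.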